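## Retrosynthetic overview

1. Target 18 ⇒ but-2-ynoate 15 by a last-step syn-hydroalumination/hydroxymethylation that sets the (Z)-enoate; 15 ⇒ diol 13 + but-2-ynoic acid 14.
2. 13 ⇒ γ-lactol 10 + benzylic phosphonate 11 (E-selective Horner–Wadsworth–Emmons opening of the lactol).
3. 10 ⇒ (Z)-enol carbamate 9, a masked γ-hydroxy aldehyde.
4. Key C–C bond (carbinol carbon to C2): 9 ⇒ 3,4-dimethoxybenzaldehyde 6 + a sparteine-derived chiral homoenolate (d3) reagent from allyl carbamate 5. This joins two carbons that are both normally electrophilic and sets both stereocentres at once.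
5. Rings: the target is acyclic; the only ring is the temporary oxolane lactol 10, formed in step 3 and opened in step 4.

Assumption: lithiation/titanation of 5 with (−)-sparteine follows the course known for (E)-but-2-enyl carbamates ((S)-lithio species, inversion on titanation, chair transition state); this is recalled and derived from that model, not checked on this substrate, and (E)-but-2-ene-1,4-diol is taken as purchasable.

## Route

Step 1
Reactants: 1 (E)-but-2-ene-1,4-diol; 2 tert-butyl(chloro)diphenylsilane; 3 N,N-diisopropylcarbamoyl chloride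
Product: 5 (E)-4-[(tert-butyldiphenylsilyl)oxy]but-2-en-1-yl N,N-diisopropylcarbamate, via mono-silyl ether 4 (not isolated)
Conditions: NaH (1.0 eq), THF, 0 °C → rt; 2 (1.0 eq), rt; then NaH (1.2 eq), 3 (1.2 eq), reflux
Reagents that add atoms: tert-butyl(chloro)diphenylsilane (2), CC(C)(C)[Si](Cl)(c1ccccc1)c1ccccc1; N,N-diisopropylcarbamoyl chloride (3), CC(C)N(C(C)C)C(=O)Cl
Why: The sparingly soluble monosodium alkoxide of the symmetrical diol is silylated once (McDougal monosilylation) and the remaining hydroxyl is then O-carbamoylated (Hoppe carbamate formation); no stereocentre is involved and the E alkene is untouched.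

Step 2
Reactants: 5 (E)-4-[(tert-butyldiphenylsilyl)oxy]but-2-en-1-yl N,N-diisopropylcarbamate; 6 3,4-dimethoxybenzaldehyde
Product: 9 (1Z,3R,4S)-3-{[(tert-butyldiphenylsilyl)oxy]methyl}-4-(3,4-dimethoxyphenyl)-4-hydroxybut-1-en-1-yl N,N-diisopropylcarbamate, via lithiated carbamate 7 (not isolated), via allyltitanium reagent 8 (not isolated)
Conditions: n-BuLi (1.15 eq), (−)-sparteine (1.2 eq), pentane/cyclohexane, −78 °C, 3 h; Ti(Oi-Pr)4 (3 eq), −78 °C; 6 (in a little THF), −78 → −40 °C; H2O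
Reagents that add atoms: 3,4-dimethoxybenzaldehyde (6), COc1ccc(C=O)cc1OC
Why: Hoppe asymmetric homoaldol reaction, in which carbamate-directed α-lithiation with (−)-sparteine gives the (S)-lithio carbamate 7 (enriched through its sparteine complex), Li→Ti exchange with inversion gives the (R)-allyltitanium homoenolate equivalent 8, and 8 adds through its γ-carbon to the aldehyde in a chair Zimmerman–Traxler transition state (aryl and CH2OSi equatorial, carbamoyloxy axial), which forms the C–C bond, the anti relationship, both stereocentres (3R,4S) and the Z enol carbamate in one operation.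

Step 3
Reactants: 9 (1Z,3R,4S)-3-{[(tert-butyldiphenylsilyl)oxy]methyl}-4-(3,4-dimethoxyphenyl)-4-hydroxybut-1-en-1-yl N,N-diisopropylcarbamate
Product: 10 (4R,5S)-4-{[(tert-butyldiphenylsilyl)oxy]methyl}-5-(3,4-dimethoxyphenyl)oxolan-2-ol (anomeric mixture)
Conditions: Hg(OAc)2 (5 mol %), MeSO3H (1.2 eq), THF/H2O 4:1, 0 °C → rt; NaHCO3
Reagents that add atoms: water, O
Why: Acid solvolysis of the enol carbamate catalysed by divalent mercury (Hoppe deblocking, run in wet THF instead of methanol), in which the activated enol double bond is captured by the γ-hydroxyl, the carbamate leaves as CO2 and i-Pr2NH, and water traps the oxocarbenium ion to give the γ-lactol; C4 and C5 are not touched, a few hours at about 0.1 M acid should be too mild to ionise the benzylic C–O bond, and the TBDPS ether survives.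

Step 4
Reactants: 10 (4R,5S)-4-{[(tert-butyldiphenylsilyl)oxy]methyl}-5-(3,4-dimethoxyphenyl)oxolan-2-ol; 11 diethyl (4-methoxybenzyl)phosphonate
Product: 13 (1S,2R)-1-(3,4-dimethoxyphenyl)-2-[(2E)-3-(4-methoxyphenyl)prop-2-en-1-yl]propane-1,3-diol, via silyl ether 12 (not isolated)
Conditions: 11 (2.5 eq), KOt-Bu (3.5 eq), THF/DMF, 0 °C → rt; then n-Bu4NF (2 eq), rt; aq. NH4Cl
Reagents that add atoms: diethyl (4-methoxybenzyl)phosphonate (11), CCOP(=O)(Cc1ccc(OC)cc1)OCC
Why: The lactol alkoxide is in equilibrium with the open γ-alkoxy aldehyde, which undergoes Horner–Wadsworth–Emmons olefination with the benzylic phosphonate anion to give the (E)-styrene and free the secondary alkoxide, after which fluoride cleaves the silyl ether in the same pot; neither stereocentre can epimerise because C2 is β to the aldehyde.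

Step 5
Reactants: 13 (1S,2R)-1-(3,4-dimethoxyphenyl)-2-[(2E)-3-(4-methoxyphenyl)prop-2-en-1-yl]propane-1,3-diol; 14 but-2-ynoic acid
Product: 15 (2R,3S)-3-(3,4-dimethoxyphenyl)-3-hydroxy-2-[(2E)-3-(4-methoxyphenyl)prop-2-en-1-yl]propyl but-2-ynoate
Conditions: 14 (1.05 eq), DCC (1.1 eq), DMAP (5 mol %), CH2Cl2, −20 → 0 °C
Reagents that add atoms: but-2-ynoic acid (14), CC#CC(=O)O
Why: Steglich esterification at low temperature selects the unhindered primary hydroxyl over the hindered secondary benzylic one; the stereocentres are untouched.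

Step 6
Reactants: 15 (2R,3S)-3-(3,4-dimethoxyphenyl)-3-hydroxy-2-[(2E)-3-(4-methoxyphenyl)prop-2-en-1-yl]propyl but-2-ynoate; 16 formaldehyde
Product: 18 (2R,3S)-3-(3,4-dimethoxyphenyl)-3-hydroxy-2-[(2E)-3-(4-methoxyphenyl)prop-2-en-1-yl]propyl (2Z)-2-(hydroxymethyl)but-2-enoate, via vinylalane 17 (not isolated)
Conditions: i-Bu2AlH (2.3 eq), N-methylmorpholine N-oxide (2.3 eq), THF, 0 °C; then HCHO (gas from cracked paraformaldehyde), 0 °C → rt; aq. potassium sodium tartrate
Reagents that add atoms: formaldehyde (16), C=O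
Why: Vinylalumination (reductive aldol) in which Lewis-base-modified i-Bu2AlH, after one equivalent is consumed by the free hydroxyl, adds H and Al syn across the ynoate to give the α-aluminated enoate 17 with CH3 cis to the ester, and formaldehyde then hydroxymethylates the C–Al bond with retention, so the Z geometry is set kinetically.

## Compound list

1 | (E)-but-2-ene-1,4-diol | OC/C=C/CO | starting material
2 | tert-butyl(chloro)diphenylsilane | CC(C)(C)[Si](Cl)(c1ccccc1)c1ccccc1 | starting material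
3 | N,N-diisopropylcarbamoyl chloride | CC(C)N(C(C)C)C(=O)Cl | starting material
4 | (E)-4-[(tert-butyldiphenylsilyl)oxy]but-2-en-1-ol | OC/C=C/CO[Si](c1ccccc1)(c1ccccc1)C(C)(C)C | intermediate
5 | (E)-4-[(tert-butyldiphenylsilyl)oxy]but-2-en-1-yl N,N-diisopropylcarbamate | CC(C)N(C(C)C)C(=O)OC/C=C/CO[Si](c1ccccc1)(c1ccccc1)C(C)(C)C | intermediate
6 | 3,4-dimethoxybenzaldehyde | COc1ccc(C=O)cc1OC | starting material
7 | [(1S,2E)-4-[(tert-butyldiphenylsilyl)oxy]-1-(N,N-diisopropylcarbamoyloxy)but-2-en-1-yl]lithium, as its (−)-sparteine complex | [Li][C@H](OC(=O)N(C(C)C)C(C)C)/C=C/CO[Si](c1ccccc1)(c1ccccc1)C(C)(C)C | intermediate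
8 | [(1R,2E)-4-[(tert-butyldiphenylsilyl)oxy]-1-(N,N-diisopropylcarbamoyloxy)but-2-en-1-yl]tri(propan-2-olato)titanium (tetravalent titanium) | CC(C)O[Ti](OC(C)C)(OC(C)C)[C@@H](OC(=O)N(C(C)C)C(C)C)/C=C/CO[Si](c1ccccc1)(c1ccccc1)C(C)(C)C | intermediate
9 | (1Z,3R,4S)-3-{[(tert-butyldiphenylsilyl)oxy]methyl}-4-(3,4-dimethoxyphenyl)-4-hydroxybut-1-en-1-yl N,N-diisopropylcarbamate | CC(C)(C)[Si](c1ccccc1)(c1ccccc1)OC[C@@H](/C=C\OC(=O)N(C(C)C)C(C)C)[C@H](O)c1ccc(OC)c(OC)c1 | intermediate
10 | (4R,5S)-4-{[(tert-butyldiphenylsilyl)oxy]methyl}-5-(3,4-dimethoxyphenyl)oxolan-2-ol (anomeric mixture) | CC(C)(C)[Si](c1ccccc1)(c1ccccc1)OC[C@H]1CC(O)O[C@@H]1c1ccc(OC)c(OC)c1 | intermediate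
11 | diethyl (4-methoxybenzyl)phosphonate | CCOP(=O)(Cc1ccc(OC)cc1)OCC | starting material
12 | (1S,2R,4E)-2-{[(tert-butyldiphenylsilyl)oxy]methyl}-1-(3,4-dimethoxyphenyl)-5-(4-methoxyphenyl)pent-4-en-1-ol | CC(C)(C)[Si](c1ccccc1)(c1ccccc1)OC[C@@H](C/C=C/c1ccc(OC)cc1)[C@H](O)c1ccc(OC)c(OC)c1 | intermediate
13 | (1S,2R)-1-(3,4-dimethoxyphenyl)-2-[(2E)-3-(4-methoxyphenyl)prop-2-en-1-yl]propane-1,3-diol | OC[C@@H](C/C=C/c1ccc(OC)cc1)[C@H](O)c1ccc(OC)c(OC)c1 | intermediate
14 | but-2-ynoic acid | CC#CC(=O)O | starting material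
15 | (2R,3S)-3-(3,4-dimethoxyphenyl)-3-hydroxy-2-[(2E)-3-(4-methoxyphenyl)prop-2-en-1-yl]propyl but-2-ynoate | CC#CC(=O)OC[C@@H](C/C=C/c1ccc(OC)cc1)[C@H](O)c1ccc(OC)c(OC)c1 | intermediate
16 | formaldehyde | C=O | starting material
17 | (2R,3S)-3-[(diisobutylalumanyl)oxy]-3-(3,4-dimethoxyphenyl)-2-[(2E)-3-(4-methoxyphenyl)prop-2-en-1-yl]propyl (2E)-2-(diisobutylalumanyl)but-2-enoate | C/C=C(/[Al](CC(C)C)CC(C)C)C(=O)OC[C@@H](C/C=C/c1ccc(OC)cc1)[C@H](O[Al](CC(C)C)CC(C)C)c1ccc(OC)c(OC)c1 | intermediate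
18 | (2R,3S)-3-(3,4-dimethoxyphenyl)-3-hydroxy-2-[(2E)-3-(4-methoxyphenyl)prop-2-en-1-yl]propyl (2Z)-2-(hydroxymethyl)but-2-enoate | C/C=C(/CO)C(=O)OC[C@@H](C/C=C/c1ccc(OC)cc1)[C@H](O)c1ccc(OC)c(OC)c1 | target

## Step count and risks

Total step count: 6. Longest linear sequence: 6 (1 → 5 → 9 → 10 → 13 → 15 → 18).

**Step 2 (key homoaldol).** The γ-CH2OSi substituent lies outside the closely precedented but-2-enyl case. The ee depends on how well the (S)-lithio·sparteine complex is enriched, which is crystallisation-driven in the parent system. Loss of silanolate from 7 by 1,4-elimination to a dienyl carbamate is also conceivable. If the absolute sense proves opposite to the assumption, the enantiomeric diamine would be needed. The fallback gives up the homoenolate disconnection and sets out from 6. (S)-4-Benzyl-1,3-oxazolidin-2-one is N-acylated with pent-4-enoyl chloride (n-BuLi, THF, −78 °C) to give (4S)-4-benzyl-3-(pent-4-enoyl)-1,3-oxazolidin-2-one F1. Its Z boron enolate (Bu2BOTf, i-Pr2NEt, CH2Cl2, −78 → 0 °C) adds to 6 in an Evans syn-aldol reaction to give (4S)-4-benzyl-3-{(2S)-2-[(S)-(3,4-dimethoxyphenyl)(hydroxy)methyl]pent-4-enoyl}-1,3-oxazolidin-2-one F2. LiBH4 (THF, 1 eq MeOH, 0 °C) removes the auxiliary to give (1S,2R)-1-(3,4-dimethoxyphenyl)-2-(prop-2-en-1-yl)propane-1,3-diol F3. Cross-metathesis of F3 with 1-ethenyl-4-methoxybenzene (second-generation Hoveyda–Grubbs catalyst, CH2Cl2, 40 °C) gives the E-styrene and rejoins the route at 13.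

**Step 4 (olefination of the lactol).** The benzylic phosphonate anion must intercept the small equilibrium share of open hydroxy aldehyde, so conversion may stall or some Z isomer may form. The fallback sets out from 10. Wittig methylenation with Ph3P=CH2 (from Ph3PCH3Br and KOt-Bu, THF, 0 °C → rt), which opens lactols reliably, gives (1S,2R)-2-{[(tert-butyldiphenylsilyl)oxy]methyl}-1-(3,4-dimethoxyphenyl)pent-4-en-1-ol F4. Cross-metathesis of F4 with 1-ethenyl-4-methoxybenzene (second-generation Hoveyda–Grubbs catalyst, CH2Cl2, 40 °C) builds the E-styrene and rejoins the route at 12, which is desilylated with n-Bu4NF to 13 as before.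

**Step 6 (late-stage hydroalumination/hydroxymethylation).** 1,4-Hydride delivery must outrun 1,2-reduction of the same ester in a substrate carrying an aluminated hydroxyl, and monomeric formaldehyde is awkward to dose. The fallback sets out from 13 and makes the acyl part separately. Ethyl but-2-ynoate is treated as in step 6 (i-Bu2AlH, N-methylmorpholine N-oxide, THF, 0 °C; HCHO) to give ethyl (2Z)-2-(hydroxymethyl)but-2-enoate F5. Silylation (t-BuMe2SiCl, imidazole, DMF) gives ethyl (2Z)-2-{[(tert-butyldimethylsilyl)oxy]methyl}but-2-enoate F6. Saponification (LiOH, THF/H2O, 0 °C) gives (2Z)-2-{[(tert-butyldimethylsilyl)oxy]methyl}but-2-enoic acid F7. Steglich coupling of F7 with 13 (DCC, DMAP cat., CH2Cl2, −20 °C) gives (2R,3S)-3-(3,4-dimethoxyphenyl)-3-hydroxy-2-[(2E)-3-(4-methoxyphenyl)prop-2-en-1-yl]propyl (2Z)-2-{[(tert-butyldimethylsilyl)oxy]methyl}but-2-enoate F8. HF·pyridine (THF, 0 °C) removes the silyl group and rejoins the route at 18.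

## Further compounds

F1 | step 2 | (4S)-4-benzyl-3-(pent-4-enoyl)-1,3-oxazolidin-2-one | C=CCCC(=O)N1[C@@H](Cc2ccccc2)COC1=O
F2 | step 2 | (4S)-4-benzyl-3-{(2S)-2-[(S)-(3,4-dimethoxyphenyl)(hydroxy)methyl]pent-4-enoyl}-1,3-oxazolidin-2-one | O=C(N1[C@@H](Cc2ccccc2)COC1=O)[C@@H](CC=C)[C@H](O)c1ccc(OC)c(OC)c1
F3 | step 2 | (1S,2R)-1-(3,4-dimethoxyphenyl)-2-(prop-2-en-1-yl)propane-1,3-diol | OC[C@@H](CC=C)[C@H](O)c1ccc(OC)c(OC)c1
F4 | step 4 | (1S,2R)-2-{[(tert-butyldiphenylsilyl)oxy]methyl}-1-(3,4-dimethoxyphenyl)pent-4-en-1-ol | CC(C)(C)[Si](c1ccccc1)(c1ccccc1)OC[C@@H](CC=C)[C@H](O)c1ccc(OC)c(OC)c1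
F5 | step 6 | ethyl (2Z)-2-(hydroxymethyl)but-2-enoate | C/C=C(/CO)C(=O)OCC
F6 | step 6 | ethyl (2Z)-2-{[(tert-butyldimethylsilyl)oxy]methyl}but-2-enoate | C/C=C(/CO[Si](C)(C)C(C)(C)C)C(=O)OCC
F7 | step 6 | (2Z)-2-{[(tert-butyldimethylsilyl)oxy]methyl}but-2-enoic acid | C/C=C(/CO[Si](C)(C)C(C)(C)C)C(=O)O
F8 | step 6 | (2R,3S)-3-(3,4-dimethoxyphenyl)-3-hydroxy-2-[(2E)-3-(4-methoxyphenyl)prop-2-en-1-yl]propyl (2Z)-2-{[(tert-butyldimethylsilyl)oxy]methyl}but-2-enoate | C/C=C(/CO[Si](C)(C)C(C)(C)C)C(=O)OC[C@@H](C/C=C/c1ccc(OC)cc1)[C@H](O)c1ccc(OC)c(OC)c1
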